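**Retrosynthetic overview**
1. Target ⇒ tetracyclic C11 ketone: the C12 methyl comes from α-methylenation/hydrogenation, the C11 acetate from hydride reduction/acetylation.
2. Ring D (oxepane) ⇒ C3–O–C16 etherification via a primary triflate; ring C (oxonane) ⇒ ring-closing metathesis at C4=C5, then hydrogenation.
3. Ring B (tetrahydrofuran) ⇒ BF3-mediated oxocarbenium annulation of a C6–C9 aldehyde onto an enol carbamate (makes O–C9 and C9–C10, unveils the C11 ketone).
4. Key C1–C2 bond ⇒ homoenolate coupling: a titanated cyclohex-2-enyl carbamate (β-anion equivalent of the later C11 ketone) adds to an α-benzyloxy aldehyde; both carbons are natural acceptor sites.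
5. Fragments: ring A carbamate from (S)-3-bromo-2-methylpropanol + methyl vinyl ketone; C2–C4 aldehyde from isoprene monoepoxide; C6–C9 aldehyde from crotonaldehyde + (Z)-crotylboronate. Ring order: A → B → C → D.

Assumption: the SMILES is taken as the exact target (this enantiomer); atom labels follow the asbestinin skeleton (C1/C10 ring fusion, C2 and C9 on the bridging oxygen, C3 quaternary, C11 acetoxy, C12 methyl, C14–C15–C16 the oxepane arm).

The stereochemical course of step 12 rests on recalled precedent for 4-alkylcyclohex-2-enyl carbamates and could not be checked here. The catalyst antipodes in steps 6 and 8 are assigned from memory of the usual sense of induction; confirm the sign at 11 and 15.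

**Step 1**
Reactants: 1 (S)-3-bromo-2-methylpropan-1-ol
Product: 2 (S)-[(3-bromo-2-methylpropoxy)methyl]benzene
Conditions: BnOC(=NH)CCl3 (1.2 equiv), TfOH (5 mol %), cyclohexane–CH2Cl2, 0 °C → rt
Reagents that add atoms: benzyl 2,2,2-trichloroacetimidate, ClC(Cl)(Cl)C(=N)OCc1ccccc1
Why: acid-catalysed O-benzylation with a trichloroacetimidate (no base, so no oxetane formation or HBr loss); the stereocentre (future C15) is untouched.

**Step 2**
Reactants: 2 (S)-[(3-bromo-2-methylpropoxy)methyl]benzene
Product: 4 (R)-4-(benzyloxy)-3-methylbutanal, via Grignard reagent 3 (not isolated)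
Conditions: Mg, I2 (cat.), THF, 40 °C; DMF, 0 °C → rt; 1 M HCl
Reagents that add atoms: N,N-dimethylformamide, CN(C)C=O
Why: Bouveault formylation of a primary Grignard reagent adds the future C1 as the aldehyde carbon without touching the stereocentre.

**Step 3**
Reactants: 4 (R)-4-(benzyloxy)-3-methylbutanal; 5 but-3-en-2-one
Product: 7 (4R)-4-[(2R)-1-(benzyloxy)propan-2-yl]cyclohex-2-en-1-one, via keto-aldehyde 6 (not isolated)
Conditions: (S)-2-[methoxy(diphenyl)methyl]pyrrolidine (5 mol %), ethyl 3,4-dihydroxybenzoate (20 mol %), neat, 4 °C, 36 h; then iPrOH, LiOH (0.2 equiv), rt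
Reagents that add atoms: none
Why: organocatalytic enamine Michael addition (the diarylprolinol ether blocks one enamine face, so Si-face attack sets C14 under catalyst control) followed by intramolecular aldol condensation (Robinson-type annulation) under mild base that does not epimerise the γ-stereocentre.

**Step 4**
Reactants: 7 (4R)-4-[(2R)-1-(benzyloxy)propan-2-yl]cyclohex-2-en-1-one
Product: 8 (1R,4R)-4-[(2R)-1-(benzyloxy)propan-2-yl]cyclohex-2-en-1-ol (trans)
Conditions: NaBH4, CeCl3·7H2O, MeOH, −78 °C
Reagents that add atoms: none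
Why: Luche 1,2-reduction; hydride adds axially to the half-chair that has the C4 side chain pseudo-equatorial, giving mainly the trans allylic alcohol (about 4:1 expected; the cis isomer is removed by chromatography).

**Step 5**
Reactants: 8 (1R,4R)-4-[(2R)-1-(benzyloxy)propan-2-yl]cyclohex-2-en-1-ol
Product: 9 (1R,4R)-4-[(2R)-1-(benzyloxy)propan-2-yl]cyclohex-2-en-1-yl N,N-diisopropylcarbamate
Conditions: NaH, ClC(O)N(iPr)2, THF, reflux
Reagents that add atoms: N,N-diisopropylcarbamoyl chloride, CC(C)N(C(C)C)C(Cl)=O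
Why: O-carbamoylation of the sodium alkoxide installs the directing and anion-stabilising group for the homoenolate step, with no stereochemical change.

**Step 6**
Reactants: 10 2-methyl-2-vinyloxirane (racemic)
Product: 11 (S)-2-(benzyloxy)-2-methylbut-3-en-1-ol
Conditions: Pd2(dba)3·CHCl3 (1 mol %), (R,R)-DACH-phenyl Trost ligand (3 mol %), BEt3 (1 mol %), BnOH (1.1 equiv), CH2Cl2, rt
Reagents that add atoms: benzyl alcohol, OCc1ccccc1
Why: Pd-catalysed dynamic kinetic asymmetric allylic etherification of the racemic vinyl epoxide (Trost DYKAT): the π-allyl palladium diastereomers interconvert and the boron-bound alkoxide is delivered to the tertiary terminus under ligand control, which sets the quaternary C3 centre (the ligand antipode is the one that gives (S)-11).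

**Step 7**
Reactants: 11 (S)-2-(benzyloxy)-2-methylbut-3-en-1-ol
Product: 12 (S)-2-(benzyloxy)-2-methylbut-3-enal
Conditions: Dess–Martin periodinane, CH2Cl2, 0 °C → rt
Reagents that add atoms: none
Why: Dess–Martin oxidation of the primary alcohol; the aldehyde has no α-hydrogen, so it can neither epimerise nor conjugate.

**Step 8**
Reactants: 13 (E)-but-2-enal; 14 2-[(2Z)-but-2-en-1-yl]-4,4,5,5-tetramethyl-1,3,2-dioxaborolane
Product: 15 (3R,4R,5E)-3-methylhepta-1,5-dien-4-ol
Conditions: (S)-TRIP [(S)-3,3'-bis(2,4,6-triisopropylphenyl)-1,1'-binaphthyl-2,2'-diyl hydrogen phosphate] (5 mol %), 4 Å MS, toluene, −30 °C; aq NaHCO3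
Reagents that add atoms: none
Why: chiral phosphoric acid-catalysed crotylboration through a chair six-membered transition state; the (Z)-boronate gives the syn product and the catalyst directs Si-face addition to the aldehyde (sets C6 and C7).

**Step 9**
Reactants: 15 (3R,4R,5E)-3-methylhepta-1,5-dien-4-ol
Product: 16 (3R,4R,5E)-4-methoxy-3-methylhepta-1,5-diene
Conditions: NaH, MeI, THF, 0 °C → rt
Reagents that add atoms: iodomethane, CI
Why: Williamson O-methylation; no stereocentre is touched.

**Step 10**
Reactants: 16 (3R,4R,5E)-4-methoxy-3-methylhepta-1,5-diene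
Product: 17 (3R,4S,5E)-4-methoxy-3-methylhept-5-en-1-ol
Conditions: 9-BBN (1.1 equiv), THF, 0 °C → rt; NaOH, H2O2
Reagents that add atoms: hydrogen peroxide, OO
Why: anti-Markovnikov hydroboration–oxidation; 9-BBN selects the terminal vinyl group over the 1,2-disubstituted propenyl group, which also carries a deactivating allylic ether.

**Step 11**
Reactants: 17 (3R,4S,5E)-4-methoxy-3-methylhept-5-en-1-ol
Product: 18 (3R,4S,5E)-4-methoxy-3-methylhept-5-enal
Conditions: Dess–Martin periodinane, CH2Cl2, 0 °C → rt
Reagents that add atoms: none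
Why: Dess–Martin oxidation; the β-stereocentre is not epimerisable.

**Step 12 (key step)**
Reactants: 9 (1R,4R)-4-[(2R)-1-(benzyloxy)propan-2-yl]cyclohex-2-en-1-yl N,N-diisopropylcarbamate; 12 (S)-2-(benzyloxy)-2-methylbut-3-enal
Product: 21 (3S,4S)-4-[(2R)-1-(benzyloxy)propan-2-yl]-3-[(1S,2S)-2-(benzyloxy)-1-hydroxy-2-methylbut-3-en-1-yl]cyclohex-1-en-1-yl N,N-diisopropylcarbamate, via allyllithium 19 (not isolated), via allyltitanium 20 (not isolated)
Conditions: s-BuLi (1.15 equiv), TMEDA, Et2O, −78 °C, 3 h; ClTi(OiPr)3 (2.5 equiv), −78 °C, 1 h; 12, −78 → −40 °C; aq NH4Cl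
Reagents that add atoms: none
Why: Hoppe homoaldol reaction: carbamate-directed deprotonation removes the pseudo-axial C11–H with retention to give the configurationally stable allyllithium 19, titanium replaces lithium with inversion (20), and this α-oxy allyltitanium (a homoenolate equivalent of the later C11 ketone) adds at its γ-carbon C1 to aldehyde 12 on the titanium-bearing face, anti to the C14 side chain, through a closed six-membered transition state that is boat-like because the allyl unit is ring-locked cis and so turns the aldehyde residue away from C14 (sets C1 and the 1,2-anti C2 carbinol, the sense known for 4-alkylcyclohex-2-enyl carbamates; C3 comes from 12 and is weakly matched, Felkin–Anh with OBn anti and vinyl outside).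

**Step 13**
Reactants: 21 homoaldol adduct; 18 (3R,4S,5E)-4-methoxy-3-methylhept-5-enal
Product: 22 (1S,3S,3aR,7S,7aS)-1-[(2S)-2-(benzyloxy)but-3-en-2-yl]-7-[(2R)-1-(benzyloxy)propan-2-yl]-3-[(2R,3S,4E)-3-methoxy-2-methylhex-4-en-1-yl]hexahydroisobenzofuran-4(1H)-one
Conditions: BF3·OEt2 (2.5 equiv), Et2O, −78 → 0 °C
Reagents that add atoms: none
Why: Hoppe tetrahydrofuran annulation (oxocarbenium/enol carbamate, Mukaiyama–Prins type): the C2 hydroxyl and 18 form an (E)-oxocarbenium ion that C10 of the enol carbamate attacks on the face of the C1–C2 bond (cis ring fusion) with the C9 substituent pseudo-equatorial (C2 and C9 substituents cis, both exo), and the carbamoyl group leaves as the carbamoyl fluoride to unveil the C11 ketone; the electron-rich enol carbamate outcompetes the deactivated C3 vinyl group (Prins pathway).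

**Step 14**
Reactants: 22 bicyclic ketone
Product: 23 tricyclic ketone (rings A–B–C; (Z)-C4=C5 in the oxonane; 3-OBn, 6-OMe, 7-Me, 16-OBn, 11-oxo)
Conditions: second-generation Hoveyda–Grubbs catalyst RuCl2(H2IMes)(=CH–C6H4-2-OiPr) (10 mol %), toluene (2 mM), 80 °C, Ar sparge
Reagents that add atoms: none
Why: ring-closing metathesis with loss of propene; the 2,9-cis tetrahydrofuran holds both olefinic arms on the same face, the nine-membered ring enforces the Z alkene, and no stereocentre is formed.

**Step 15**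
Reactants: 23 tricyclic ketone
Product: 24 tricyclic keto-diol (saturated oxonane; 3-OH, 16-OH, 11-oxo)
Conditions: H2 (1 atm), Pd/C (10 wt %), EtOAc–EtOH, rt
Reagents that add atoms: none
Why: heterogeneous hydrogenation saturates C4=C5 and hydrogenolyses both benzyl ethers in one operation; no stereocentre is created (C4 and C5 become CH2).

**Step 16**
Reactants: 24 tricyclic keto-diol
Product: 26 tetracyclic 11-ketone (oxepane closed; C12 still CH2), via primary triflate 25 (not isolated)
Conditions: Tf2O (1.1 equiv), 2,6-lutidine (3 equiv), CH2Cl2, −78 → 0 °C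
Reagents that add atoms: none
Why: chemoselective triflation of the primary C16 alcohol followed by intramolecular Williamson-type SN2 displacement by the tertiary C3 hydroxyl closes the seven-membered ring D trans-fused to ring A; no stereocentre is affected.

**Step 17**
Reactants: 26 tetracyclic 11-ketone
Product: 30 12-methylene-11-ketone, via lithium enolate 27 (not isolated), via Mannich base 28 (not isolated), via ammonium iodide 29 (not isolated)
Conditions: LiN(SiMe3)2, THF, −78 °C; Me2N=CH2 I, −78 → 0 °C; MeI, CH2Cl2, rt; DBU, rt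
Reagents that add atoms: N,N-dimethylmethyleneiminium iodide (Eschenmoser's salt), C=[N+](C)C.[I-]
Why: Eschenmoser methylenation: kinetic enolisation occurs at the C12 methylene (C10–H is tertiary, equatorial and hindered), followed by Mannich reaction, N-methylation and E1cB elimination.

**Step 18**
Reactants: 30 12-methylene-11-ketone
Product: 31 12-methyl-11-ketone (methyl cis to the C10–C9 bond)
Conditions: H2 (1 atm), Pd/C (10 wt %), EtOAc, 0 °C, short reaction time
Reagents that add atoms: none
Why: heterogeneous hydrogenation of the exocyclic enone: the trans-fused oxepane locks ring A as a chair with the C10–C9 bond axial, which shields one face of C12, so hydrogen is delivered from the opposite H1/H10 face and the methyl ends cis to C9 (sets C12 kinetically; the axial methyl is the less stable epimer, so 31 is kept away from base).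

**Step 19**
Reactants: 31 12-methyl-11-ketone
Product: 33 target CNP0289153.2, via aluminium alkoxide 32 (not isolated)
Conditions: iBu2AlH (1.2 equiv), CH2Cl2, −78 °C; then pyridine, DMAP, Ac2O, −78 °C → rt
Reagents that add atoms: acetic anhydride, CC(=O)OC(C)=O
Why: one-pot reductive acetylation: the non-basic hydride attacks C11 from the unhindered H1/H10 face (axial attack; the other face is flanked by the axial C12 methyl and C10–C9 bond), giving the equatorial alkoxide cis to the methyl (sets C11), which is acetylated in situ.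

Minor enantiomers carried in from steps 3, 6 and 8 become diastereomers at 21 and 22 and are removed there by chromatography.

**Compound list**
1 | (S)-3-bromo-2-methylpropan-1-ol | OC[C@H](C)CBr | starting material
2 | (S)-[(3-bromo-2-methylpropoxy)methyl]benzene | c1ccccc1COC[C@H](C)CBr | intermediate
3 | [(S)-3-(benzyloxy)-2-methylpropyl]magnesium bromide | c1ccccc1COC[C@H](C)C[Mg]Br | intermediate
4 | (R)-4-(benzyloxy)-3-methylbutanal | c1ccccc1COC[C@H](C)CC=O | intermediate
5 | but-3-en-2-one | C=CC(C)=O | starting material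
6 | (2S)-2-[(2R)-1-(benzyloxy)propan-2-yl]-5-oxohexanal | c1ccccc1COC[C@H](C)[C@@H](C=O)CCC(C)=O | intermediate
7 | (4R)-4-[(2R)-1-(benzyloxy)propan-2-yl]cyclohex-2-en-1-one | c1ccccc1COC[C@H](C)[C@@H]2CCC(=O)C=C2 | intermediate
8 | (1R,4R)-4-[(2R)-1-(benzyloxy)propan-2-yl]cyclohex-2-en-1-ol (trans) | c1ccccc1COC[C@H](C)[C@@H]2CC[C@@H](O)C=C2 | intermediate
9 | (1R,4R)-4-[(2R)-1-(benzyloxy)propan-2-yl]cyclohex-2-en-1-yl N,N-diisopropylcarbamate | c1ccccc1COC[C@H](C)[C@@H]2CC[C@@H](OC(=O)N(C(C)C)C(C)C)C=C2 | intermediate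
10 | 2-methyl-2-vinyloxirane (racemic) | C=CC1(C)CO1 | starting material
11 | (S)-2-(benzyloxy)-2-methylbut-3-en-1-ol | OC[C@@](C)(OCc1ccccc1)C=C | intermediate
12 | (S)-2-(benzyloxy)-2-methylbut-3-enal | O=C[C@@](C)(OCc1ccccc1)C=C | intermediate
13 | (E)-but-2-enal | C/C=C/C=O | starting material
14 | 2-[(2Z)-but-2-en-1-yl]-4,4,5,5-tetramethyl-1,3,2-dioxaborolane | C/C=C\CB1OC(C)(C)C(C)(C)O1 | starting material
15 | (3R,4R,5E)-3-methylhepta-1,5-dien-4-ol (syn) | O[C@H](/C=C/C)[C@H](C)C=C | intermediate
16 | (3R,4R,5E)-4-methoxy-3-methylhepta-1,5-diene | CO[C@H](/C=C/C)[C@H](C)C=C | intermediate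
17 | (3R,4S,5E)-4-methoxy-3-methylhept-5-en-1-ol | CO[C@H](/C=C/C)[C@H](C)CCO | intermediate
18 | (3R,4S,5E)-4-methoxy-3-methylhept-5-enal | CO[C@H](/C=C/C)[C@H](C)CC=O | intermediate
19 | 1-lithio derivative of 9 (lithium on the face of the removed hydrogen; TMEDA complex) | c1ccccc1COC[C@H](C)[C@@H]2CC[C@@]([Li])(OC(=O)N(C(C)C)C(C)C)C=C2 | intermediate
20 | 1-(triisopropoxytitanio) derivative of 9 (titanium on the opposite face) | c1ccccc1COC[C@H](C)[C@@H]2CC[C@]([Ti](OC(C)C)(OC(C)C)OC(C)C)(OC(=O)N(C(C)C)C(C)C)C=C2 | intermediate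
21 | (3S,4S)-4-[(2R)-1-(benzyloxy)propan-2-yl]-3-[(1S,2S)-2-(benzyloxy)-1-hydroxy-2-methylbut-3-en-1-yl]cyclohex-1-en-1-yl N,N-diisopropylcarbamate | c1ccccc1COC[C@H](C)[C@@H]2CCC(OC(=O)N(C(C)C)C(C)C)=C[C@H]2[C@H](O)[C@@](C)(OCc3ccccc3)C=C | intermediate
22 | (1S,3S,3aR,7S,7aS)-1-[(2S)-2-(benzyloxy)but-3-en-2-yl]-7-[(2R)-1-(benzyloxy)propan-2-yl]-3-[(2R,3S,4E)-3-methoxy-2-methylhex-4-en-1-yl]hexahydroisobenzofuran-4(1H)-one | c1ccccc1COC[C@H](C)[C@@H]2CCC(=O)[C@@H]3[C@H]2[C@H](O[C@H]3C[C@@H](C)[C@H](OC)/C=C/C)[C@@](C)(OCc4ccccc4)C=C | intermediate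
23 | tricyclic ketone: 22 ring-closed between C4 and C5 ((Z)-alkene in the oxonane bridging C2 and C9); 3-benzyloxy-3-methyl, 6-methoxy, 7-methyl, 16-benzyloxy, 11-oxo | c1ccccc1COC[C@H](C)[C@@H]2CCC(=O)[C@@H]3[C@H]2[C@@H]4O[C@H]3C[C@@H](C)[C@H](OC)/C=C\[C@]4(C)OCc5ccccc5 | intermediate
24 | tricyclic keto-diol: saturated oxonane, 3-hydroxy-3-methyl, C14 (R)-1-hydroxypropan-2-yl, 11-oxo | OC[C@H](C)[C@@H]2CCC(=O)[C@@H]3[C@H]2[C@@H]4O[C@H]3C[C@@H](C)[C@H](OC)CC[C@]4(C)O | intermediate
25 | 16-O-trifluoromethanesulfonate of 24 | FC(F)(F)S(=O)(=O)OC[C@H](C)[C@@H]2CCC(=O)[C@@H]3[C@H]2[C@@H]4O[C@H]3C[C@@H](C)[C@H](OC)CC[C@]4(C)O | intermediate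
26 | tetracyclic 11-ketone (target skeleton with C11 ketone and unsubstituted C12) | CO[C@@H]1CC[C@]2(C)OC[C@H](C)[C@@H]3CCC(=O)[C@@H]4[C@H]3[C@@H]2O[C@H]4C[C@H]1C | intermediate
27 | lithium C11=C12 enolate of 26 | CO[C@@H]1CC[C@]2(C)OC[C@H](C)[C@@H]3CC=C(O[Li])[C@@H]4[C@H]3[C@@H]2O[C@H]4C[C@H]1C | intermediate
28 | 12-[(dimethylamino)methyl] derivative of 26 (C12 epimer mixture) | CO[C@@H]1CC[C@]2(C)OC[C@H](C)[C@@H]3CC(CN(C)C)C(=O)[C@@H]4[C@H]3[C@@H]2O[C@H]4C[C@H]1C | intermediate
29 | 12-[(trimethylammonio)methyl] derivative of 26, iodide | CO[C@@H]1CC[C@]2(C)OC[C@H](C)[C@@H]3CC(C[N+](C)(C)C)C(=O)[C@@H]4[C@H]3[C@@H]2O[C@H]4C[C@H]1C.[I-] | intermediate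
30 | 12-methylene-11-ketone | CO[C@@H]1CC[C@]2(C)OC[C@H](C)[C@@H]3CC(=C)C(=O)[C@@H]4[C@H]3[C@@H]2O[C@H]4C[C@H]1C | intermediate
31 | 12-methyl-11-ketone (methyl cis to C10–C9 and C1–C2) | CO[C@@H]1CC[C@]2(C)OC[C@H](C)[C@@H]3C[C@@H](C)C(=O)[C@@H]4[C@H]3[C@@H]2O[C@H]4C[C@H]1C | intermediate
32 | diisobutylaluminium 11-alkoxide (oxygen cis to the C12 methyl) | CO[C@@H]1CC[C@]2(C)OC[C@H](C)[C@@H]3C[C@@H](C)[C@@H](O[Al](CC(C)C)CC(C)C)[C@@H]4[C@H]3[C@@H]2O[C@H]4C[C@H]1C | intermediate
33 | CNP0289153.2 (11-acetate) | CO[C@@H]1CC[C@]2(C)OC[C@H](C)[C@@H]3C[C@@H](C)[C@@H](OC(C)=O)[C@@H]4[C@H]3[C@@H]2O[C@H]4C[C@H]1C | target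

**Step count**
Total: 19 steps. Longest linear sequence: 13 steps (steps 1–5, then 12–19).

**Three steps most likely to fail**

Step 12 (homoaldol). The C–C bond formation and the face selectivity are expected to follow the known behaviour of this carbamate class, but the C2 configuration depends on the shape of the closed transition state with a ring-locked allyl unit and an α-quaternary aldehyde; a chair-like transition state would give the C2 epimer. The fallback sets out from 9 and 12 and no longer relies on the addition for C2. The coupling is run as before and any (3S,4S)-3-[(1R,2S)-2-(benzyloxy)-1-hydroxy-2-methylbut-3-en-1-yl] epimer of 21, F1, is combined with 21. The mixture is oxidised with Dess–Martin periodinane to the single (3S,4S)-3-[(2S)-2-(benzyloxy)-2-methylbut-3-enoyl]cyclohexenyl carbamate F2. This ketone is reduced under reagent control with (R)-2-methyl-CBS-oxazaborolidine and catecholborane in toluene at −78 °C (hydride to the Re face, with the quaternary C3 as the large group). The fallback comes back to the route at 21.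

Step 14 (ring-closing metathesis). One olefin sits on a fully substituted carbon next to a bulky benzyl ether and the other is internal, so closure of the nine-membered ring may stall or dimerise. The fallback sets out from 22 and forms ring D before ring C. Both benzyl ethers are removed oxidatively without touching the alkenes (DDQ, wet CH2Cl2, 525 nm light) to give the diol diene F3. Tf2O and 2,6-lutidine convert it, through the primary triflate F4, into the oxepane diene F5, in which the C3 vinyl group is tied back in its final orientation and the benzyl ether is gone. Ring-closing metathesis of F5 with the same ruthenium catalyst gives the tetracyclic alkene F6. H2 over Pd/C then saturates C4=C5, and the fallback comes back at 26 (steps 15 and 16 are skipped).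

Step 18 (C12 by hydrogenation). Double-bond migration on palladium, incomplete face selectivity, or epimerisation of the axial methyl could erode C12. The fallback sets out from 30 and replaces the hydrogenation by conjugate reduction with kinetic protonation. LiBH(s-Bu)3 (1.05 equiv) in THF at −78 °C adds hydride to the exocyclic carbon and gives the regiodefined lithium enolate F7. This is protonated at −78 °C by 2,6-di-tert-butyl-4-methylphenol from the face away from the axial C10–C9 bond. The fallback comes back at 31, which is taken directly into step 19.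

**Further compounds**
F1 | step 12 | (3S,4S)-4-[(2R)-1-(benzyloxy)propan-2-yl]-3-[(1R,2S)-2-(benzyloxy)-1-hydroxy-2-methylbut-3-en-1-yl]cyclohex-1-en-1-yl N,N-diisopropylcarbamate (C2 epimer of 21) | c1ccccc1COC[C@H](C)[C@@H]2CCC(OC(=O)N(C(C)C)C(C)C)=C[C@H]2[C@@H](O)[C@@](C)(OCc3ccccc3)C=C
F2 | step 12 | (3S,4S)-4-[(2R)-1-(benzyloxy)propan-2-yl]-3-[(2S)-2-(benzyloxy)-2-methylbut-3-enoyl]cyclohex-1-en-1-yl N,N-diisopropylcarbamate | c1ccccc1COC[C@H](C)[C@@H]2CCC(OC(=O)N(C(C)C)C(C)C)=C[C@H]2C(=O)[C@@](C)(OCc3ccccc3)C=C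
F3 | step 14 | bis-debenzylated 22 (3-OH, 16-OH diol diene) | OC[C@H](C)[C@@H]2CCC(=O)[C@@H]3[C@H]2[C@H](O[C@H]3C[C@@H](C)[C@H](OC)/C=C/C)[C@@](C)(O)C=C
F4 | step 14 | 16-O-trifluoromethanesulfonate of F3 (not isolated) | FC(F)(F)S(=O)(=O)OC[C@H](C)[C@@H]2CCC(=O)[C@@H]3[C@H]2[C@H](O[C@H]3C[C@@H](C)[C@H](OC)/C=C/C)[C@@](C)(O)C=C
F5 | step 14 | oxepane diene (rings A, B, D; C3 vinyl and C6 propenyl still open) | C=C[C@]2(C)OC[C@H](C)[C@@H]3CCC(=O)[C@@H]4[C@H]3[C@@H]2O[C@H]4C[C@@H](C)[C@H](OC)/C=C/C
F6 | step 14 | tetracyclic (Z)-4,5-ene 11-ketone | CO[C@@H]1/C=C\[C@]2(C)OC[C@H](C)[C@@H]3CCC(=O)[C@@H]4[C@H]3[C@@H]2O[C@H]4C[C@H]1C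
F7 | step 18 | lithium C11=C12 enolate of the 12-methyl ketone (not isolated) | CO[C@@H]1CC[C@]2(C)OC[C@H](C)[C@@H]3CC(C)=C(O[Li])[C@@H]4[C@H]3[C@@H]2O[C@H]4C[C@H]1C
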